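**Plan**
- Retrosynthesis: the C9 hydroxyl is taken back to an allylic C–H of ring B, C12=C13 is cut (Wittig) to release the C13–C16 tail, C1–C11 is cut (Ireland–Claisen from a C3 allylic propanoate), and last the two ring-B bonds C5–C6 and C9–C10 are cut.
- Enabling feature: ring B is a cyclohexene whose C7=C8 double bond lies across the ring from the spiro atom C5, with the C8 methyl 1,4 to C5. That is the pattern of an isoprene [4+2] adduct of an exocyclic C5=C10 enone, so the cut leaves (S)-3-methyl-2-methylidenecyclopentanone and isoprene.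
- Forward: ring A is dressed from cyclopentenone (conjugate methylation, α-methylenation), ring B is closed by the Diels–Alder reaction, the C1 ketone is transposed to a C3 allylic alcohol, the Claisen rearrangement installs C11/C12, the tail made from methyl (R)-3-hydroxy-2-methylpropanoate is joined by Wittig reaction, and C9 is oxygenated last.
- Stereochemistry: C4 from the ligand-controlled conjugate addition; C5 from diene approach anti to the C4 methyl; the temporary C3 centre from epoxidation anti to that methyl, relayed suprafacially to C1 and, through ketene acetal geometry, to C11; C15 from the chiral pool; C9 from the oxazaborolidine catalyst.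

Key step: step 4

Remark: target locants are used for all intermediates (ring A = C1–C5, C1 bears the side chain, C4 the methyl, C5 is the spiro atom; ring B = C5–C10 with C7=C8, C8 methyl, C9 OH; chain C11–C16); in this numbering the target is (1R,4S,5S,9S,11R,15S).

**Step 1**
Reactants: 1 cyclopent-2-en-1-one
Product: 3 (S)-trimethyl[(3-methylcyclopent-1-en-1-yl)oxy]silane, via zinc enolate 2 (not isolated)
Conditions: Me2Zn, Cu(OTf)2 (2 mol %), (S)-binaphthyl-2,2'-diyl N,N-bis[(R)-1-phenylethyl]phosphoramidite (4 mol %), PhMe, −30 °C; then Me3SiOTf, 0 °C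
Reagents that add atoms: dimethylzinc (C[Zn]C); trimethylsilyl trifluoromethanesulfonate (C[Si](C)(C)OS(=O)(=O)C(F)(F)F)
Why: Copper-catalysed enantioselective conjugate addition, in which the copper–phosphoramidite complex transfers methyl from zinc to one enantioface of the enone and should set C4 as (S) (the facial sense this ligand shows for (S)-3-alkylcycloalkanones), while O-silylation of the zinc enolate stores the enolate regiochemistry (double bond toward the future C5) in an isolable silyl enol ether.

**Step 2**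
Reactants: 3 (S)-trimethyl[(3-methylcyclopent-1-en-1-yl)oxy]silane
Product: 4 (2S,3S)-2-[(dimethylamino)methyl]-3-methylcyclopentan-1-one
Conditions: CH2=NMe2 I, CH2Cl2, rt; aq. NaHCO3 work-up
Reagents that add atoms: dimethylmethylideneammonium iodide (C=[N+](C)C.[I-])
Why: Mannich reaction of a silyl enol ether with a preformed iminium salt, where C–C bond formation can only occur at the enol carbon (future C5), trans to the C4 methyl, and the new centre is erased again in the next step.

**Step 3**
Reactants: 4 (2S,3S)-2-[(dimethylamino)methyl]-3-methylcyclopentan-1-one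
Product: 6 (S)-3-methyl-2-methylidenecyclopentan-1-one, via methiodide 5 (not isolated)
Conditions: MeI, Et2O, rt; then NaHCO3, CH2Cl2/H2O, rt; dried CH2Cl2 solution used at once
Reagents that add atoms: none
Why: Exhaustive N-methylation followed by base-induced β-elimination (E1cB through the ketone enolate) expels trimethylamine and unveils the exocyclic C5=C10 enone without touching C4, and immediate use of the solution avoids self-dimerisation of the labile enone.

**Step 4**
Reactants: 6 (S)-3-methyl-2-methylidenecyclopentan-1-one; 7 isoprene (2-methylbuta-1,3-diene)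
Product: 8 (4S,5R)-4,8-dimethylspiro[4.5]dec-7-en-1-one
Conditions: 7 (5 equiv), Me2AlCl (0.2 equiv), CH2Cl2, −78 → −20 °C
Reagents that add atoms: none
Why: Me2AlCl binds the C1 carbonyl and lowers the LUMO of the exocyclic C5=C10 enone, which then undergoes a concerted, asynchronous [4+2] cycloaddition with s-cis isoprene, the C9–C10 bond (diene CH2 next to the methyl-bearing carbon to the enone β-carbon) running ahead of the C5–C6 bond. The closest known reaction type is the Lewis acid promoted Diels–Alder reaction of 2-methylidenecycloalkanones with 2-substituted butadienes, which gives spiro[4.5]decenones. Ring B closes in this single intermolecular [4+2] event as a six-membered carbocycle by formation of both C5–C6 and C9–C10, C5 becoming the spiro atom. The only new stereocentre, C5, is controlled by the adjacent C4 methyl: the diene adds to the enone face opposite to it, so that C6 ends trans and C10 cis to that methyl. The step needs para regioselectivity (C8 methyl 1,4 to C5), secured by the match of the large LUMO coefficient at C10 with the large HOMO coefficient at the isoprene terminus flanking the methyl-bearing carbon, and it needs this facial selectivity, secured by the C4 methyl sitting directly beside the reacting carbon; C5=C10 is the only activated alkene, so chemoselectivity is not in question.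

**Step 5**
Reactants: 8 (4S,5R)-4,8-dimethylspiro[4.5]dec-7-en-1-one
Product: 10 (4S,5R)-4,8-dimethylspiro[4.5]deca-2,7-dien-1-one, via silyl enol ether 9 (not isolated)
Conditions: LiN(iPr)2, Me3SiCl, THF, −78 °C; then Pd(OAc)2 (1.05 equiv), MeCN, rt
Reagents that add atoms: none
Why: Saegusa–Ito dehydrogenation, in which C2 is the only enolisable position because C5 is quaternary, and palladation of the silyl enol ether followed by β-hydride elimination gives the C2=C3 enone while the unactivated C7=C8 alkene is left alone.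

**Step 6**
Reactants: 10 (4S,5R)-4,8-dimethylspiro[4.5]deca-2,7-dien-1-one
Product: 11 (2S,3S,4R,5R)-2,3-epoxy-4,8-dimethylspiro[4.5]dec-7-en-1-one (epoxide trans to the C4 methyl)
Conditions: 30% H2O2, NaOH (cat.), MeOH, 0 °C
Reagents that add atoms: hydrogen peroxide (OO)
Why: Weitz–Scheffer nucleophilic epoxidation, in which hydroperoxide adds to C3 on the face opposite the neighbouring C4 methyl and the enolate closes the epoxide on that face (fixing C2 and C3), while the electron-rich C7=C8 alkene does not react with the nucleophilic oxidant.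

**Step 7**
Reactants: 11 (2S,3S,4R,5R)-2,3-epoxy-4,8-dimethylspiro[4.5]dec-7-en-1-one
Product: 12 (3R,4R,5S)-4,8-dimethylspiro[4.5]deca-1,7-dien-3-ol
Conditions: N2H4·H2O, AcOH (cat.), MeOH, 0 °C → rt
Reagents that add atoms: none
Why: Wharton transposition, in which the epoxy hydrazone fragments with loss of N2 to the C1=C2 alkene and the C3 alcohol, and since the C3–O bond is never broken the hydroxyl keeps the epoxide configuration (trans to the C4 methyl, on the face of C6).

**Step 8**
Reactants: 12 (3R,4R,5S)-4,8-dimethylspiro[4.5]deca-1,7-dien-3-ol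
Product: 13 (3R,4R,5S)-4,8-dimethylspiro[4.5]deca-1,7-dien-3-yl propanoate
Conditions: (EtCO)2O, Et3N, DMAP (cat.), CH2Cl2, rt
Reagents that add atoms: propanoic anhydride (CCC(=O)OC(=O)CC)
Why: DMAP-catalysed acylation of a secondary allylic alcohol, with retention at C3, installs the three-carbon unit that becomes C11, its methyl and C12.

**Step 9**
Reactants: 13 (3R,4R,5S)-4,8-dimethylspiro[4.5]deca-1,7-dien-3-yl propanoate
Product: 16 (2S)-2-[(1R,4S,5R)-4,8-dimethylspiro[4.5]deca-2,7-dien-1-yl]propanoic acid, via silyl ketene acetal 14 (not isolated), via silyl ester 15 (not isolated)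
Conditions: LiN(iPr)2, THF/DMPU, −78 °C; tBuMe2SiCl; −78 → 60 °C; then 1 M HCl, rt
Reagents that add atoms: none
Why: Ireland–Claisen rearrangement, in which enolisation in THF/DMPU gives the (Z)-silyl ketene acetal, the suprafacial [3,3] shift delivers C11 to C1 on the face that carried the C3 oxygen (setting C1, cis to C6), and the boat-like transition state favoured for cycloalkenyl (Z)-ketene acetals, with both the silyloxy group and the C11 methyl pointing away from ring A, sets C11 in the configuration of the target (descriptor S here only because C12 is still a carboxyl carbon).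

**Step 10**
Reactants: 16 (2S)-2-[(1R,4S,5R)-4,8-dimethylspiro[4.5]deca-2,7-dien-1-yl]propanoic acid
Product: 17 (2S)-2-[(1R,4S,5R)-4,8-dimethylspiro[4.5]deca-2,7-dien-1-yl]propan-1-ol
Conditions: LiAlH4, THF, 0 °C → rt
Reagents that add atoms: none
Why: Hydride reduction of the carboxylic acid to the primary alcohol, which affects neither a stereocentre nor an alkene.

**Step 11**
Reactants: 17 (2S)-2-[(1R,4S,5R)-4,8-dimethylspiro[4.5]deca-2,7-dien-1-yl]propan-1-ol
Product: 18 (2S)-2-[(1R,4S,5R)-4,8-dimethylspiro[4.5]deca-2,7-dien-1-yl]propanal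
Conditions: Dess–Martin periodinane, NaHCO3, CH2Cl2, 0 °C → rt
Reagents that add atoms: none
Why: Dess–Martin oxidation under buffered, non-epimerising conditions gives the α-branched aldehyde without touching the alkenes or the C11 centre.

**Step 12**
Reactants: 19 methyl (R)-3-hydroxy-2-methylpropanoate
Product: 20 methyl (R)-3-[(tert-butyldimethylsilyl)oxy]-2-methylpropanoate
Conditions: tBuMe2SiCl, imidazole, CH2Cl2, rt
Reagents that add atoms: tert-butyldimethylsilyl chloride (CC(C)(C)[Si](C)(C)Cl)
Why: Standard silylation of the primary alcohol (future C16 oxygen), in which the chiral-pool centre C15 takes no part.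

**Step 13**
Reactants: 20 methyl (R)-3-[(tert-butyldimethylsilyl)oxy]-2-methylpropanoate
Product: 21 (S)-3-[(tert-butyldimethylsilyl)oxy]-2-methylpropan-1-ol
Conditions: LiBH4, MeOH (1 equiv), Et2O, 0 °C → rt
Reagents that add atoms: none
Why: Borohydride reduction of the ester to the primary alcohol (future C14) proceeds without epimerisation of the adjacent centre, since the reagent is not basic enough to enolise the ester.

**Step 14**
Reactants: 21 (S)-3-[(tert-butyldimethylsilyl)oxy]-2-methylpropan-1-ol
Product: 22 (R)-tert-butyl(3-iodo-2-methylpropoxy)dimethylsilane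
Conditions: I2, PPh3, imidazole, CH2Cl2, 0 °C → rt
Reagents that add atoms: iodine (II)
Why: Appel-type iodination converts the primary alcohol into the iodide by SN2 displacement at C14 and leaves C15 untouched.

**Step 15**
Reactants: 22 (R)-tert-butyl(3-iodo-2-methylpropoxy)dimethylsilane
Product: 23 {(3S)-4-[(tert-butyldimethylsilyl)oxy]-3-methylbutyl}triphenylphosphonium iodide
Conditions: Ph3PCH3Br, n-BuLi, THF, 0 °C; then 22, 0 °C → rt
Reagents that add atoms: methyltriphenylphosphonium bromide (C[P+](c1ccccc1)(c1ccccc1)c1ccccc1.[Br-])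
Why: C-alkylation of methylidenetriphenylphosphorane by a primary iodide inserts the C13 carbon and gives the homologous phosphonium salt in one operation, the reacting carbon C14 not being stereogenic.

**Step 16**
Reactants: 18 (2S)-2-[(1R,4S,5R)-4,8-dimethylspiro[4.5]deca-2,7-dien-1-yl]propanal; 23 {(3S)-4-[(tert-butyldimethylsilyl)oxy]-3-methylbutyl}triphenylphosphonium iodide
Product: 25 tert-butyl{[(2S,4Z,6R)-6-[(1R,4S,5R)-4,8-dimethylspiro[4.5]deca-2,7-dien-1-yl]-2-methylhept-4-en-1-yl]oxy}dimethylsilane, via phosphorus ylide 24 (not isolated)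
Conditions: 23, NaN(SiMe3)2, THF, −78 → 0 °C; then 18, −78 °C → rt
Reagents that add atoms: none
Why: Wittig olefination with a non-stabilised ylide under lithium-free conditions joins C12 to C13 (Z-selective, the geometry being irrelevant because the alkene is reduced next) at low temperature, where the α-stereocentre C11 of the aldehyde should not epimerise.

**Step 17**
Reactants: 25 tert-butyl{[(2S,4Z,6R)-6-[(1R,4S,5R)-4,8-dimethylspiro[4.5]deca-2,7-dien-1-yl]-2-methylhept-4-en-1-yl]oxy}dimethylsilane
Product: 26 tert-butyl{[(2S,6R)-6-[(1R,4S,5R)-4,8-dimethylspiro[4.5]dec-7-en-1-yl]-2-methylheptyl]oxy}dimethylsilane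
Conditions: TsNHNH2 (excess), NaOAc, DME/H2O, reflux
Reagents that add atoms: none
Why: Diimide formed in situ transfers hydrogen in a concerted syn fashion and reduces the strained cis-disubstituted C2=C3 and the Z-disubstituted C12=C13 alkenes far faster than the trisubstituted C7=C8 alkene, and no stereocentre is created.

**Step 18**
Reactants: 26 tert-butyl{[(2S,6R)-6-[(1R,4S,5R)-4,8-dimethylspiro[4.5]dec-7-en-1-yl]-2-methylheptyl]oxy}dimethylsilane
Product: 28 (2S,6R)-6-[(1R,4S,5R)-4,8-dimethylspiro[4.5]dec-7-en-1-yl]-2-methylheptyl acetate, via primary alcohol 27 (not isolated)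
Conditions: Bu4NF, THF, rt; then Ac2O, Et3N, DMAP, rt
Reagents that add atoms: acetic anhydride (CC(=O)OC(C)=O)
Why: Fluoride cleaves the silyl ether and the liberated primary alkoxide is acetylated in the same flask, so the C16 acetate is in place before any secondary hydroxyl exists in the molecule.

**Step 19**
Reactants: 28 (2S,6R)-6-[(1R,4S,5R)-4,8-dimethylspiro[4.5]dec-7-en-1-yl]-2-methylheptyl acetate
Product: 30 (2S,6R)-6-[(1R,4S,5S)-4,8-dimethyl-9-oxospiro[4.5]dec-7-en-1-yl]-2-methylheptyl acetate, via allylic alcohol 29 (not isolated)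
Conditions: SeO2 (0.5 equiv), tBuOOH, CH2Cl2, rt; aqueous work-up; then Dess–Martin periodinane, NaHCO3, CH2Cl2, rt
Reagents that add atoms: selenium dioxide (O=[Se]=O); tert-butyl hydroperoxide (CC(C)(C)OO)
Why: Riley allylic oxidation, in which SeO2 undergoes an ene reaction at C7 with transfer of a C9 hydrogen and a [2,3] shift that returns the double bond to C7=C8 and places oxygen on the ring methylene attached to the more substituted alkene carbon (C9, not C6), after which Dess–Martin oxidation converges both C9 epimers and any enone already formed on one enone.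

**Step 20**
Reactants: 30 (2S,6R)-6-[(1R,4S,5S)-4,8-dimethyl-9-oxospiro[4.5]dec-7-en-1-yl]-2-methylheptyl acetate
Product: 31 (2S,6R)-6-[(1R,4S,5S,9S)-9-hydroxy-4,8-dimethylspiro[4.5]dec-7-en-1-yl]-2-methylheptyl acetate
Conditions: (R)-Me-CBS oxazaborolidine [(R)-1-methyl-3,3-diphenylhexahydropyrrolo[1,2-c][1,3,2]oxazaborole] (0.2 equiv), BH3·SMe2, THF, −40 °C; MeOH quench
Reagents that add atoms: none
Why: Corey–Bakshi–Shibata reduction, in which the oxazaborolidine–borane complex binds the carbonyl lone pair on the C10 side, with the α-methylalkenyl carbon C8 as the large group, and delivers hydride in 1,2-fashion to the face that should give (9S) under catalyst control, the acetate not being reduced at this temperature.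

**Compound list**
1 | cyclopent-2-en-1-one | O=C1C=CCC1 | starting material
2 | methylzinc (S)-3-methylcyclopent-1-en-1-olate | C[Zn]OC1=C[C@@H](C)CC1 | intermediate (not isolated)
3 | (S)-trimethyl[(3-methylcyclopent-1-en-1-yl)oxy]silane | C[Si](C)(C)OC1=C[C@@H](C)CC1 | intermediate
4 | (2S,3S)-2-[(dimethylamino)methyl]-3-methylcyclopentan-1-one | O=C1CC[C@H](C)[C@H]1CN(C)C | intermediate
5 | N,N,N-trimethyl-1-[(1S,2S)-2-methyl-5-oxocyclopentyl]methanaminium iodide | O=C1CC[C@H](C)[C@H]1C[N+](C)(C)C.[I-] | intermediate (not isolated)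
6 | (S)-3-methyl-2-methylidenecyclopentan-1-one | O=C1CC[C@H](C)C1=C | intermediate
7 | isoprene (2-methylbuta-1,3-diene) | C=CC(C)=C | starting material
8 | (4S,5R)-4,8-dimethylspiro[4.5]dec-7-en-1-one | O=C1CC[C@H](C)[C@@]12CC=C(C)CC2 | intermediate
9 | trimethyl{[(4S,5R)-4,8-dimethylspiro[4.5]deca-1,7-dien-1-yl]oxy}silane | C[Si](C)(C)OC1=CC[C@H](C)[C@@]12CC=C(C)CC2 | intermediate (not isolated)
10 | (4S,5R)-4,8-dimethylspiro[4.5]deca-2,7-dien-1-one | O=C1C=C[C@H](C)[C@@]12CC=C(C)CC2 | intermediate
11 | (2S,3S,4R,5R)-2,3-epoxy-4,8-dimethylspiro[4.5]dec-7-en-1-one | O=C1[C@H]3O[C@H]3[C@H](C)[C@@]12CC=C(C)CC2 | intermediate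
12 | (3R,4R,5S)-4,8-dimethylspiro[4.5]deca-1,7-dien-3-ol | C1=C[C@@H](O)[C@H](C)[C@@]12CC=C(C)CC2 | intermediate
13 | (3R,4R,5S)-4,8-dimethylspiro[4.5]deca-1,7-dien-3-yl propanoate | C1=C[C@@H](OC(=O)CC)[C@H](C)[C@@]12CC=C(C)CC2 | intermediate
14 | (Z)-tert-butyldimethylsilyl ketene acetal of 13 (methyl cis to the silyloxy group) | C1=C[C@@H](O/C(O[Si](C)(C)C(C)(C)C)=C/C)[C@H](C)[C@@]12CC=C(C)CC2 | intermediate (not isolated)
15 | tert-butyldimethylsilyl (2S)-2-[(1R,4S,5R)-4,8-dimethylspiro[4.5]deca-2,7-dien-1-yl]propanoate | CC(C)(C)[Si](C)(C)OC(=O)[C@@H](C)[C@H]1C=C[C@H](C)[C@@]12CC=C(C)CC2 | intermediate (not isolated)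
16 | (2S)-2-[(1R,4S,5R)-4,8-dimethylspiro[4.5]deca-2,7-dien-1-yl]propanoic acid | OC(=O)[C@@H](C)[C@H]1C=C[C@H](C)[C@@]12CC=C(C)CC2 | intermediate
17 | (2S)-2-[(1R,4S,5R)-4,8-dimethylspiro[4.5]deca-2,7-dien-1-yl]propan-1-ol | OC[C@@H](C)[C@H]1C=C[C@H](C)[C@@]12CC=C(C)CC2 | intermediate
18 | (2S)-2-[(1R,4S,5R)-4,8-dimethylspiro[4.5]deca-2,7-dien-1-yl]propanal | O=C[C@@H](C)[C@H]1C=C[C@H](C)[C@@]12CC=C(C)CC2 | intermediate
19 | methyl (R)-3-hydroxy-2-methylpropanoate | OC[C@@H](C)C(=O)OC | starting material
20 | methyl (R)-3-[(tert-butyldimethylsilyl)oxy]-2-methylpropanoate | CC(C)(C)[Si](C)(C)OC[C@@H](C)C(=O)OC | intermediate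
21 | (S)-3-[(tert-butyldimethylsilyl)oxy]-2-methylpropan-1-ol | CC(C)(C)[Si](C)(C)OC[C@@H](C)CO | intermediate
22 | (R)-tert-butyl(3-iodo-2-methylpropoxy)dimethylsilane | CC(C)(C)[Si](C)(C)OC[C@@H](C)CI | intermediate
23 | {(3S)-4-[(tert-butyldimethylsilyl)oxy]-3-methylbutyl}triphenylphosphonium iodide | CC(C)(C)[Si](C)(C)OC[C@@H](C)CC[P+](c1ccccc1)(c1ccccc1)c1ccccc1.[I-] | intermediate
24 | {(3S)-4-[(tert-butyldimethylsilyl)oxy]-3-methylbutylidene}triphenylphosphorane | CC(C)(C)[Si](C)(C)OC[C@@H](C)CC=P(c1ccccc1)(c1ccccc1)c1ccccc1 | intermediate (not isolated)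
25 | tert-butyl{[(2S,4Z,6R)-6-[(1R,4S,5R)-4,8-dimethylspiro[4.5]deca-2,7-dien-1-yl]-2-methylhept-4-en-1-yl]oxy}dimethylsilane | CC(C)(C)[Si](C)(C)OC[C@@H](C)C/C=C\[C@@H](C)[C@H]1C=C[C@H](C)[C@@]12CC=C(C)CC2 | intermediate
26 | tert-butyl{[(2S,6R)-6-[(1R,4S,5R)-4,8-dimethylspiro[4.5]dec-7-en-1-yl]-2-methylheptyl]oxy}dimethylsilane | CC(C)(C)[Si](C)(C)OC[C@@H](C)CCC[C@@H](C)[C@H]1CC[C@H](C)[C@@]12CC=C(C)CC2 | intermediate
27 | (2S,6R)-6-[(1R,4S,5R)-4,8-dimethylspiro[4.5]dec-7-en-1-yl]-2-methylheptan-1-ol | OC[C@@H](C)CCC[C@@H](C)[C@H]1CC[C@H](C)[C@@]12CC=C(C)CC2 | intermediate (not isolated)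
28 | (2S,6R)-6-[(1R,4S,5R)-4,8-dimethylspiro[4.5]dec-7-en-1-yl]-2-methylheptyl acetate | CC(=O)OC[C@@H](C)CCC[C@@H](C)[C@H]1CC[C@H](C)[C@@]12CC=C(C)CC2 | intermediate
29 | (2S,6R)-6-[(1R,4S,5S)-9-hydroxy-4,8-dimethylspiro[4.5]dec-7-en-1-yl]-2-methylheptyl acetate, both C9 epimers | CC(=O)OC[C@@H](C)CCC[C@@H](C)[C@H]1CC[C@H](C)[C@@]12CC=C(C)C(O)C2 | intermediate (not isolated)
30 | (2S,6R)-6-[(1R,4S,5S)-4,8-dimethyl-9-oxospiro[4.5]dec-7-en-1-yl]-2-methylheptyl acetate | CC(=O)OC[C@@H](C)CCC[C@@H](C)[C@H]1CC[C@H](C)[C@@]12CC=C(C)C(=O)C2 | intermediate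
31 | (2S,6R)-6-[(1R,4S,5S,9S)-9-hydroxy-4,8-dimethylspiro[4.5]dec-7-en-1-yl]-2-methylheptyl acetate | CC(=O)OC[C@@H](C)CCC[C@@H](C)[C@H]1CC[C@H](C)[C@@]12CC=C(C)[C@@H](O)C2 | target

**Step count**
Total: 20 steps. Longest linear sequence: 16 steps (steps 1–11 and 16–20); the tail branch is steps 12–15.

**Steps most likely to fail**

Step 9 (Ireland–Claisen). The rearrangement may leak between boat-like and chair-like transition states, or the ketene acetal may not form with uniform geometry; either would erode the configuration at C11, while the suprafacial transfer to C1 is not at risk. The fallback sets C11 with an auxiliary instead of in the pericyclic step. Setting out from alcohol 12, Johnson–Claisen rearrangement with triethyl orthoacetate and catalytic propanoic acid at 140 °C should give, with the same transfer to C1, ethyl 2-[(1S,4S,5R)-4,8-dimethylspiro[4.5]deca-2,7-dien-1-yl]acetate F1. Saponification (LiOH, THF/H2O) would give 2-[(1S,4S,5R)-4,8-dimethylspiro[4.5]deca-2,7-dien-1-yl]acetic acid F2. Activation as the pivaloyl mixed anhydride and reaction with lithiated (S)-4-benzyl-1,3-oxazolidin-2-one would give (4S)-4-benzyl-3-{2-[(1S,4S,5R)-4,8-dimethylspiro[4.5]deca-2,7-dien-1-yl]acetyl}-1,3-oxazolidin-2-one F3. Methylation of its sodium Z-enolate (NaN(SiMe3)2, MeI, THF, −78 °C) anti to the benzyl group would give (4S)-4-benzyl-3-{(2S)-2-[(1R,4S,5R)-4,8-dimethylspiro[4.5]deca-2,7-dien-1-yl]propanoyl}-1,3-oxazolidin-2-one F4. Reductive removal of the auxiliary with LiBH4 comes back to the route at alcohol 17.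

Step 7 (Wharton transposition). Hydrazone formation at the C1 carbonyl, which is flanked by the quaternary spiro carbon, may be slow, so that attack of hydrazine on the epoxide and over-reduction compete and little allylic alcohol is formed. The fallback runs the transposition as a radical fragmentation. Setting out from epoxy ketone 11, reduction with NaBH4/CeCl3 in MeOH would give 2,3-epoxy-4,8-dimethylspiro[4.5]dec-7-en-1-ol F5 (either C1 epimer serves). Acylation with 1,1'-thiocarbonyldiimidazole would give the O-(2,3-epoxy-4,8-dimethylspiro[4.5]dec-7-en-1-yl) imidazole-1-carbothioate F6. With Bu3SnH and AIBN in refluxing benzene the C1 radical opens the adjacent epoxide to the C3 alkoxy radical, which takes up hydrogen; the C3–O bond is untouched, and the sequence comes back to the route at allylic alcohol 12.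

Step 4 (Diels–Alder). Hetero-Diels–Alder self-dimerisation of enone 6 and Lewis acid induced oligomerisation of isoprene may outrun the cycloaddition, and facial selectivity would erode if warming were needed. The fallback activates the dienophile as an oxocarbenium ion (ionic Diels–Alder reaction of an enone ketal) while forming the same two bonds. Setting out from enone 6, ketalisation with 1,2-bis(trimethylsilyloxy)ethane and catalytic Me3SiOTf at −78 °C would give (7S)-7-methyl-6-methylidene-1,4-dioxaspiro[4.4]nonane F7. With isoprene and catalytic Me3SiOTf at −78 °C the ring-opened 2-alkoxyallyl cation should add para-selectively and anti to the methyl group and reclose to (4S,5R)-4,8-dimethylspiro[4.5]dec-7-en-1-one ethylene ketal F8. Mild aqueous acid (pyridinium tosylate, acetone/H2O) comes back to the route at ketone 8.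

**Further compounds**
F1 | step 9 | ethyl 2-[(1S,4S,5R)-4,8-dimethylspiro[4.5]deca-2,7-dien-1-yl]acetate | CCOC(=O)C[C@H]1C=C[C@H](C)[C@@]12CC=C(C)CC2
F2 | step 9 | 2-[(1S,4S,5R)-4,8-dimethylspiro[4.5]deca-2,7-dien-1-yl]acetic acid | OC(=O)C[C@H]1C=C[C@H](C)[C@@]12CC=C(C)CC2
F3 | step 9 | (4S)-4-benzyl-3-{2-[(1S,4S,5R)-4,8-dimethylspiro[4.5]deca-2,7-dien-1-yl]acetyl}-1,3-oxazolidin-2-one | O=C(C[C@H]1C=C[C@H](C)[C@@]12CC=C(C)CC2)N3[C@@H](Cc4ccccc4)COC3=O
F4 | step 9 | (4S)-4-benzyl-3-{(2S)-2-[(1R,4S,5R)-4,8-dimethylspiro[4.5]deca-2,7-dien-1-yl]propanoyl}-1,3-oxazolidin-2-one | O=C([C@@H](C)[C@H]1C=C[C@H](C)[C@@]12CC=C(C)CC2)N3[C@@H](Cc4ccccc4)COC3=O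
F5 | step 7 | 2,3-epoxy-4,8-dimethylspiro[4.5]dec-7-en-1-ol (epoxide as in 11, C1 epimers) | OC1[C@H]3O[C@H]3[C@H](C)[C@@]12CC=C(C)CC2
F6 | step 7 | O-(2,3-epoxy-4,8-dimethylspiro[4.5]dec-7-en-1-yl) 1H-imidazole-1-carbothioate | S=C(OC1[C@H]3O[C@H]3[C@H](C)[C@@]12CC=C(C)CC2)n4ccnc4
F7 | step 4 | (7S)-7-methyl-6-methylidene-1,4-dioxaspiro[4.4]nonane | C=C1[C@@H](C)CCC12OCCO2
F8 | step 4 | (4S,5R)-4,8-dimethylspiro[4.5]dec-7-en-1-one ethylene ketal | C13(OCCO3)CC[C@H](C)[C@@]12CC=C(C)CC2
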